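**Plan**

- Cuts: the C7 silyl ether comes off last; ring C is opened at O1–C2 and C4–C4a to give the aryl (E)-3-methoxy-2-arylacrylate 14; the C8–prenyl bond goes back to a [3,3] shift from the C7 oxygen; the ester C–O bond separates acid 4 from phenol 9.
- Forward: arylacetate 1 gives methoxyacrylic acid 4 (ring B); isovanillin 5 gives propargyl ether phenol 9 (ring A); esterification, semihydrogenation, Claisen shift to C8 and silylation give 14; ring C is closed last in one photochemical operation, then desilylation.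
- Enabling feature: in ring A the ester oxygen O1 sits on C8a, whose ortho carbon C8 (prenyl) and para carbon C6 (OMe) are both substituted, so C4a is the only carbon where a migrating acyl group can settle and re-aromatise.
- Stereochemistry: the target has no stereocentre; the E enol ether geometry set in step 1 is lost on ring closure.

Key step: step 9

Remark: atoms are numbered as in chromen-4-one (O1, C2, C3, C4, C4a, C5 to C8, C8a); for the ring A precursors these numbers mean the future positions.

**Route**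

Step 1
Reactants: 1 methyl (3,4-dimethoxyphenyl)acetate
Product: 3 methyl (E)-2-(3,4-dimethoxyphenyl)-3-methoxyprop-2-enoate, via sodium formyl-ester enolate 2 (not isolated)
Conditions: NaH, HCO2Me, DMF, 0 °C → rt; then Me2SO4, rt
Reagents that add atoms: methyl formate, COC=O; dimethyl sulfate, COS(=O)(=O)OC
Why: Crossed Claisen condensation with methyl formate gives the sodium enolate of the α-formyl ester, and dimethyl sulfate alkylates its hard oxygen (O-alkylation of a β-dicarbonyl enolate), the E enol ether with OMe anti to the ester being the expected main isomer of this standard β-methoxyacrylate preparation.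

Step 2
Reactants: 3 methyl (E)-2-(3,4-dimethoxyphenyl)-3-methoxyprop-2-enoate
Product: 4 (E)-2-(3,4-dimethoxyphenyl)-3-methoxyprop-2-enoic acid
Conditions: LiOH, THF/MeOH/H2O, 40 °C; then aq. HCl to pH 3, 0 °C
Reagents that add atoms: lithium hydroxide, [Li+].[OH-]
Why: Saponification by acyl–oxygen cleavage; methanol as cosolvent makes any exchange at the β-carbon of this vinylogous carbonate degenerate, and cold, mild acidification should leave the enol ether intact.

Step 3
Reactants: 5 isovanillin (3-hydroxy-4-methoxybenzaldehyde); 6 3-chloro-3-methylbut-1-yne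
Product: 7 4-methoxy-3-(2-methylbut-3-yn-2-yloxy)benzaldehyde
Conditions: K2CO3, KI, CuI (cat.), DMF, 60 °C
Reagents that add atoms: none
Why: Copper-assisted O-alkylation of the phenoxide by the tertiary propargylic chloride (Williamson-type etherification through the copper acetylide), the standard entry to aryl 1,1-dimethylpropargyl ethers, run well below the temperature at which such ethers cyclise to chromenes.

Step 4
Reactants: 7 4-methoxy-3-(2-methylbut-3-yn-2-yloxy)benzaldehyde
Product: 9 4-methoxy-3-(2-methylbut-3-yn-2-yloxy)phenol, via aryl formate 8 (not isolated)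
Conditions: mCPBA, CH2Cl2, 0 °C → rt; aq. NaHCO3 wash; then K2CO3 (cat.), MeOH, rt
Reagents that add atoms: mCPBA, OOC(=O)c1cccc(Cl)c1
Why: Baeyer–Villiger (Dakin-type) oxidation in which the electron-rich aryl group, para to OMe, migrates to give the formate, which is then methanolysed; the terminal alkyne is inert to the peracid, which is why the oxidation is placed before any alkene is present.

Step 5
Reactants: 4 (E)-2-(3,4-dimethoxyphenyl)-3-methoxyprop-2-enoic acid; 9 4-methoxy-3-(2-methylbut-3-yn-2-yloxy)phenol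
Product: 10 [4-methoxy-3-(2-methylbut-3-yn-2-yloxy)phenyl] (E)-2-(3,4-dimethoxyphenyl)-3-methoxyprop-2-enoate
Conditions: DCC, DMAP (cat.), CH2Cl2, 0 °C → rt
Reagents that add atoms: none
Why: Steglich esterification, in which DMAP relays the acyl group from the O-acylisourea to the phenol under neutral conditions that leave the enol ether and the tertiary propargylic ether untouched.

Step 6
Reactants: 10 [4-methoxy-3-(2-methylbut-3-yn-2-yloxy)phenyl] (E)-2-(3,4-dimethoxyphenyl)-3-methoxyprop-2-enoate
Product: 11 [4-methoxy-3-(2-methylbut-3-en-2-yloxy)phenyl] (E)-2-(3,4-dimethoxyphenyl)-3-methoxyprop-2-enoate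
Conditions: H2 (1 atm), Pd/CaCO3 poisoned with Pb(OAc)2, quinoline, EtOAc, rt
Reagents that add atoms: none
Why: Lindlar semihydrogenation should stop at the terminal alkene on the poisoned catalyst, while the trisubstituted conjugated enol ether and the aryl ester are not reduced.

Step 7
Reactants: 11 [4-methoxy-3-(2-methylbut-3-en-2-yloxy)phenyl] (E)-2-(3,4-dimethoxyphenyl)-3-methoxyprop-2-enoate
Product: 13 [3-hydroxy-4-methoxy-2-(3-methylbut-2-enyl)phenyl] (E)-2-(3,4-dimethoxyphenyl)-3-methoxyprop-2-enoate, via ortho-dienone 12 (not isolated)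
Conditions: PhNEt2, 140 °C, argon
Reagents that add atoms: none
Why: Aromatic Claisen rearrangement, in which the [3,3] shift delivers the allyl terminus to the only unsubstituted ortho carbon of the ether oxygen (the future C8) with allylic inversion of 1,1-dimethylallyl to prenyl, and dienone 12 tautomerises to the phenol; the other ortho carbon carries OMe, and the basic solvent suppresses acid-catalysed chroman formation.

Step 8
Reactants: 13 [3-hydroxy-4-methoxy-2-(3-methylbut-2-enyl)phenyl] (E)-2-(3,4-dimethoxyphenyl)-3-methoxyprop-2-enoate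
Product: 14 [3-(tert-butyldimethylsilyloxy)-4-methoxy-2-(3-methylbut-2-enyl)phenyl] (E)-2-(3,4-dimethoxyphenyl)-3-methoxyprop-2-enoate
Conditions: TBSOTf, 2,6-lutidine, CH2Cl2, 0 °C
Reagents that add atoms: tert-butyldimethylsilyl triflate, CC(C)(C)[Si](C)(C)OS(=O)(=O)C(F)(F)F
Why: Silylation of the hindered phenol with a silyl triflate and a non-nucleophilic base, so that nothing present can attack the aryl ester; the silyl ether keeps the C7 oxygen from adding to the prenyl double bond during irradiation.

Step 9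
Reactants: 14 [3-(tert-butyldimethylsilyloxy)-4-methoxy-2-(3-methylbut-2-enyl)phenyl] (E)-2-(3,4-dimethoxyphenyl)-3-methoxyprop-2-enoate
Product: 17 7-(tert-butyldimethylsilyloxy)-3-(3,4-dimethoxyphenyl)-6-methoxy-8-(3-methylbut-2-enyl)chromen-4-one, via acyl dienone 15 (not isolated), via hydroxyaryl ketone 16 (not isolated)
Conditions: hν (254 nm, low-pressure Hg lamp, quartz flow coil), degassed cyclohexane (5 mM), 20 °C; then Et3N (cat.), 40 °C
Reagents that add atoms: none
Why: Excitation of the aryl ester breaks the O1–acyl bond homolytically, and the caged phenoxyl/acyl radical pair recombines at C4a to give dienone 15, which enolises to the hydrogen-bonded 2-hydroxyaryl ketone 16 (C4–C4a formed). The closest known reaction types are the photo-Fries rearrangement of aryl esters of α,β-unsaturated acids (aryl cinnamates to 2′-hydroxychalcones, aryl 3-methylbut-2-enoates to chroman-4-ones) and the closure of 2-hydroxyaryl β-alkoxyvinyl ketones to chromones. Ring C then closes by 6-endo-trig conjugate addition of O1 to the methoxy-bearing carbon C2 followed by elimination of methanol (O1–C2 formed), completed by the catalytic amine. No stereocentre is created, and E/Z isomerisation of the enol ether under light is harmless because both isomers of 16 converge on the same chromone through the rotatable addition intermediate. The step needs acyl return at C4a alone, and ring A secures this: the other ortho carbon C8 carries the prenyl group and the para carbon C6 carries OMe, so recombination there gives adducts that cannot tautomerise and fall back to the radical pair, while the vinyl-type acyl radical does not lose CO. The neutral medium leaves the prenyl group and the silyl ether alone.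

Step 10
Reactants: 17 7-(tert-butyldimethylsilyloxy)-3-(3,4-dimethoxyphenyl)-6-methoxy-8-(3-methylbut-2-enyl)chromen-4-one
Product: 18 3-(3,4-dimethoxyphenyl)-7-hydroxy-6-methoxy-8-(3-methylbut-2-enyl)chromen-4-one (EANPDB:LEGU_00008)
Conditions: TBAF, AcOH, THF, 0 °C → rt
Reagents that add atoms: none
Why: Fluoride-induced cleavage of the aryl silyl ether (desilylation), buffered with acetic acid so that the phenoxide is protonated at once and the base-sensitive pyranone ring is not exposed to unbuffered fluoride.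

**Compound list**

1 | methyl (3,4-dimethoxyphenyl)acetate | COC(=O)Cc1ccc(OC)c(OC)c1 | starting material
2 | sodium 2-(3,4-dimethoxyphenyl)-3-methoxy-3-oxoprop-1-en-1-olate (enolate of the α-formyl ester, delocalised, geometry not fixed) | COC(=O)C(=C[O-])c1ccc(OC)c(OC)c1.[Na+] | intermediate
3 | methyl (E)-2-(3,4-dimethoxyphenyl)-3-methoxyprop-2-enoate | CO/C=C(/C(=O)OC)c1ccc(OC)c(OC)c1 | intermediate
4 | (E)-2-(3,4-dimethoxyphenyl)-3-methoxyprop-2-enoic acid | CO/C=C(/C(=O)O)c1ccc(OC)c(OC)c1 | intermediate
5 | isovanillin (3-hydroxy-4-methoxybenzaldehyde) | COc1ccc(C=O)cc1O | starting material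
6 | 3-chloro-3-methylbut-1-yne | C#CC(C)(C)Cl | starting material
7 | 4-methoxy-3-(2-methylbut-3-yn-2-yloxy)benzaldehyde | COc1ccc(C=O)cc1OC(C)(C)C#C | intermediate
8 | [4-methoxy-3-(2-methylbut-3-yn-2-yloxy)phenyl] formate | COc1ccc(OC=O)cc1OC(C)(C)C#C | intermediate
9 | 4-methoxy-3-(2-methylbut-3-yn-2-yloxy)phenol | COc1ccc(O)cc1OC(C)(C)C#C | intermediate
10 | [4-methoxy-3-(2-methylbut-3-yn-2-yloxy)phenyl] (E)-2-(3,4-dimethoxyphenyl)-3-methoxyprop-2-enoate | CO/C=C(/C(=O)Oc1ccc(OC)c(OC(C)(C)C#C)c1)c1ccc(OC)c(OC)c1 | intermediate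
11 | [4-methoxy-3-(2-methylbut-3-en-2-yloxy)phenyl] (E)-2-(3,4-dimethoxyphenyl)-3-methoxyprop-2-enoate | CO/C=C(/C(=O)Oc1ccc(OC)c(OC(C)(C)C=C)c1)c1ccc(OC)c(OC)c1 | intermediate
12 | [4-methoxy-6-(3-methylbut-2-enyl)-5-oxocyclohexa-1,3-dien-1-yl] (E)-2-(3,4-dimethoxyphenyl)-3-methoxyprop-2-enoate (racemic at the ring sp3 carbon) | CO/C=C(/C(=O)OC1=CC=C(OC)C(=O)C1CC=C(C)C)c1ccc(OC)c(OC)c1 | intermediate
13 | [3-hydroxy-4-methoxy-2-(3-methylbut-2-enyl)phenyl] (E)-2-(3,4-dimethoxyphenyl)-3-methoxyprop-2-enoate | CO/C=C(/C(=O)Oc1ccc(OC)c(O)c1CC=C(C)C)c1ccc(OC)c(OC)c1 | intermediate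
14 | [3-(tert-butyldimethylsilyloxy)-4-methoxy-2-(3-methylbut-2-enyl)phenyl] (E)-2-(3,4-dimethoxyphenyl)-3-methoxyprop-2-enoate | CO/C=C(/C(=O)Oc1ccc(OC)c(O[Si](C)(C)C(C)(C)C)c1CC=C(C)C)c1ccc(OC)c(OC)c1 | intermediate
15 | 3-(tert-butyldimethylsilyloxy)-6-[2-(3,4-dimethoxyphenyl)-3-methoxyprop-2-enoyl]-4-methoxy-2-(3-methylbut-2-enyl)cyclohexa-2,4-dien-1-one (racemic at C6 of the dienone, E/Z mixture at the enol ether) | COC=C(C(=O)C1C=C(OC)C(O[Si](C)(C)C(C)(C)C)=C(CC=C(C)C)C1=O)c1ccc(OC)c(OC)c1 | intermediate
16 | 1-[4-(tert-butyldimethylsilyloxy)-2-hydroxy-5-methoxy-3-(3-methylbut-2-enyl)phenyl]-2-(3,4-dimethoxyphenyl)-3-methoxyprop-2-en-1-one (E/Z mixture) | COC=C(C(=O)c1cc(OC)c(O[Si](C)(C)C(C)(C)C)c(CC=C(C)C)c1O)c1ccc(OC)c(OC)c1 | intermediate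
17 | 7-(tert-butyldimethylsilyloxy)-3-(3,4-dimethoxyphenyl)-6-methoxy-8-(3-methylbut-2-enyl)chromen-4-one | COc1ccc(-c2coc3c(CC=C(C)C)c(O[Si](C)(C)C(C)(C)C)c(OC)cc3c2=O)cc1OC | intermediate
18 | 3-(3,4-dimethoxyphenyl)-7-hydroxy-6-methoxy-8-(3-methylbut-2-enyl)chromen-4-one | COc1ccc(-c2coc3c(CC=C(C)C)c(O)c(OC)cc3c2=O)cc1OC | target

**Totals**

Total step count: 10. Longest linear sequence: 8 steps (5 to 18 through steps 3 to 10; the branch from 1 through steps 1, 2 and 5 to 10 is equally long).

**Steps most likely to fail**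

1. Step 9. The radical pair may escape the solvent cage and be lost by hydrogen abstraction. Light may be wasted on E/Z isomerisation of the enol ether or absorbed by the chromone as it accumulates. The freed O1 phenol may photo-add to the neighbouring prenyl double bond before ring C closes.

   Fallback (classical isoflavone construction with the Claisen shift last; sets out from 1, comes back at 18): saponification of 1 (LiOH) would give (3,4-dimethoxyphenyl)acetic acid F1. Friedel–Crafts acylation of commercial 4-methoxybenzene-1,3-diol with it in BF3·OEt2 at 85 °C would give the deoxybenzoin 1-(2,4-dihydroxy-5-methoxyphenyl)-2-(3,4-dimethoxyphenyl)ethanone F2. N,N-Dimethylformamide dimethyl acetal in THF at 60 °C would convert this into the enaminone 1-(2,4-dihydroxy-5-methoxyphenyl)-2-(3,4-dimethoxyphenyl)-3-(dimethylamino)prop-2-en-1-one F3, which is not isolated and closes with loss of dimethylamine to 3-(3,4-dimethoxyphenyl)-7-hydroxy-6-methoxychromen-4-one F4. O-Alkylation with 6 (K2CO3, KI, CuI, DMF) would give 3-(3,4-dimethoxyphenyl)-6-methoxy-7-(2-methylbut-3-yn-2-yloxy)chromen-4-one F5, and semihydrogenation as in step 6 would give 3-(3,4-dimethoxyphenyl)-6-methoxy-7-(2-methylbut-3-en-2-yloxy)chromen-4-one F6. Claisen rearrangement in PhNEt2, where the OMe group on C6 leaves only C8 open, would pass through 3-(3,4-dimethoxyphenyl)-6-methoxy-8-(3-methylbut-2-enyl)-8H-chromene-4,7-dione F7 and tautomerise to 18.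

2. Step 7. The tertiary allyl group may be lost by elimination before it migrates. Migration may run on through the OMe-bearing ortho carbon to the position para to the ether oxygen. The new phenol may cyclise onto the prenyl double bond, or the aryl ester may suffer at the required temperature.

   Fallback (plain allyl transfer followed by olefin cross-metathesis; sets out from 5, comes back at 13): allylation of 5 (allyl bromide, K2CO3, acetone) would give 4-methoxy-3-(prop-2-enyloxy)benzaldehyde F8. Baeyer–Villiger oxidation with mCPBA would give [4-methoxy-3-(prop-2-enyloxy)phenyl] formate F9, and methanolysis would give 4-methoxy-3-(prop-2-enyloxy)phenol F10. Esterification with 4 as in step 5 would give [4-methoxy-3-(prop-2-enyloxy)phenyl] (E)-2-(3,4-dimethoxyphenyl)-3-methoxyprop-2-enoate F11. Claisen rearrangement (PhNEt2, 190 °C) would pass through [4-methoxy-5-oxo-6-(prop-2-enyl)cyclohexa-1,3-dien-1-yl] (E)-2-(3,4-dimethoxyphenyl)-3-methoxyprop-2-enoate F12 to [3-hydroxy-4-methoxy-2-(prop-2-enyl)phenyl] (E)-2-(3,4-dimethoxyphenyl)-3-methoxyprop-2-enoate F13. Cross-metathesis with 2-methylbut-2-ene (second-generation Grubbs catalyst, RuCl2(=CHPh)(PCy3)(H2IMes), CH2Cl2, 40 °C) would turn the allyl group into prenyl and give 13.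

3. Step 5. Acyl transfer from the hindered, electron-rich O-acylisourea to the phenol may be slow, so that rearrangement to the N-acylurea takes over.

   Fallback (pre-formed acyl chloride in place of carbodiimide activation; sets out from 4, comes back at 10): oxalyl chloride with catalytic DMF in CH2Cl2 would give (E)-2-(3,4-dimethoxyphenyl)-3-methoxyprop-2-enoyl chloride F14, which would acylate phenol 9 in acetone over K2CO3 at 0 °C to rt to give 10.

**Further compounds**

F1 | step 9 | (3,4-dimethoxyphenyl)acetic acid | OC(=O)Cc1ccc(OC)c(OC)c1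
F2 | step 9 | 1-(2,4-dihydroxy-5-methoxyphenyl)-2-(3,4-dimethoxyphenyl)ethanone | COc1ccc(CC(=O)c2cc(OC)c(O)cc2O)cc1OC
F3 | step 9 | 1-(2,4-dihydroxy-5-methoxyphenyl)-2-(3,4-dimethoxyphenyl)-3-(dimethylamino)prop-2-en-1-one | CN(C)C=C(C(=O)c1cc(OC)c(O)cc1O)c1ccc(OC)c(OC)c1
F4 | step 9 | 3-(3,4-dimethoxyphenyl)-7-hydroxy-6-methoxychromen-4-one | COc1ccc(-c2coc3cc(O)c(OC)cc3c2=O)cc1OC
F5 | step 9 | 3-(3,4-dimethoxyphenyl)-6-methoxy-7-(2-methylbut-3-yn-2-yloxy)chromen-4-one | COc1ccc(-c2coc3cc(OC(C)(C)C#C)c(OC)cc3c2=O)cc1OC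
F6 | step 9 | 3-(3,4-dimethoxyphenyl)-6-methoxy-7-(2-methylbut-3-en-2-yloxy)chromen-4-one | COc1ccc(-c2coc3cc(OC(C)(C)C=C)c(OC)cc3c2=O)cc1OC
F7 | step 9 | 3-(3,4-dimethoxyphenyl)-6-methoxy-8-(3-methylbut-2-enyl)-8H-chromene-4,7-dione (racemic at C8) | COc1ccc(C2=COC3=C(C2=O)C=C(OC)C(=O)C3CC=C(C)C)cc1OC
F8 | step 7 | 4-methoxy-3-(prop-2-enyloxy)benzaldehyde | COc1ccc(C=O)cc1OCC=C
F9 | step 7 | [4-methoxy-3-(prop-2-enyloxy)phenyl] formate | COc1ccc(OC=O)cc1OCC=C
F10 | step 7 | 4-methoxy-3-(prop-2-enyloxy)phenol | COc1ccc(O)cc1OCC=C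
F11 | step 7 | [4-methoxy-3-(prop-2-enyloxy)phenyl] (E)-2-(3,4-dimethoxyphenyl)-3-methoxyprop-2-enoate | CO/C=C(/C(=O)Oc1ccc(OC)c(OCC=C)c1)c1ccc(OC)c(OC)c1
F12 | step 7 | [4-methoxy-5-oxo-6-(prop-2-enyl)cyclohexa-1,3-dien-1-yl] (E)-2-(3,4-dimethoxyphenyl)-3-methoxyprop-2-enoate (racemic at the ring sp3 carbon) | CO/C=C(/C(=O)OC1=CC=C(OC)C(=O)C1CC=C)c1ccc(OC)c(OC)c1
F13 | step 7 | [3-hydroxy-4-methoxy-2-(prop-2-enyl)phenyl] (E)-2-(3,4-dimethoxyphenyl)-3-methoxyprop-2-enoate | CO/C=C(/C(=O)Oc1ccc(OC)c(O)c1CC=C)c1ccc(OC)c(OC)c1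
F14 | step 5 | (E)-2-(3,4-dimethoxyphenyl)-3-methoxyprop-2-enoyl chloride | CO/C=C(/C(=O)Cl)c1ccc(OC)c(OC)c1
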